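## Retrosynthetic overview

1. Numbering (dictyol): ring A = C1–C5 (C3=C4, 4-Me). Ring B = C1, C5–C10 (C10=C20H2, 6-OH, side chain at C7). Oxolane = C11–C14 + O, and C15 carries the acetate.
2. Feature used: both ring-fusion hydrogens sit at the γ-end of an allyl unit (H–C5–C4=C3 and H–C1–C10=C20). Together these form the skipped 1,5-diene C3=C4–C5–C1–C10=C20 across the A/B fusion bond. Two retro reductive allylic transpositions convert it into the conjugated diene C4=C5–C1=C10 with oxygen at C3 and C20, which is the 4-alkylidenecyclopentenone 22.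
3. Key disconnection: 22 ⇒ acyclic allene-yne 21 + CO by a Rh(I) allenic Pauson–Khand [2+2+1]. It forms C1–C5, C2–C3 and C3–C4 and closes rings A and B in one operation, with the complete side chain in place.
4. 21 ⇒ alkene 16 + propargylic phosphate 19 (C9–C10, SN2'). The oxolane comes from epoxide opening (O–C14), C11 from chelate-controlled methyl addition, and C6/C7 from a crotonate-imide syn-aldol with but-2-ynal.
5. Ring order: oxolane first, then rings A and B together. After that C5–H is set by retro-ene from a reagent-set C3 carbinol, and finally C1–H together with C10=C20.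

Key step: step 12

Remark: CIP descriptors are given in dictyol numbering. The descriptors of C5 and C6 change along the route only because substituent priorities change, not the geometry. The ent-Shi ketone (L-fructose series) is taken as an accessible catalyst.

## Route

Step 1
Reactants: 1 (R)-4-benzyl-1,3-oxazolidin-2-one; 2 (E)-but-2-enoyl chloride
Product: 3 (R)-4-benzyl-3-[(E)-but-2-enoyl]-1,3-oxazolidin-2-one
Conditions: n-BuLi, THF, −78 °C; then 2, −78 → 0 °C
Reagents that add atoms: none
Why: N-acylation of the lithiated oxazolidinone with an acid chloride is the standard entry to the imide, and no stereocentre is formed.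

Step 2
Reactants: 3 crotonate imide; 4 but-2-ynal
Product: 7 (R)-4-benzyl-3-[(2R,3R)-2-ethenyl-3-hydroxyhex-4-ynoyl]-1,3-oxazolidin-2-one, via boron dienolate 5 (not isolated), via boron aldolate 6 (not isolated)
Conditions: Bu2BOTf, Et3N, CH2Cl2, −78 → 0 °C; 4, −78 °C; then MeOH, pH 7 buffer, H2O2, 0 °C
Reagents that add atoms: dibutylboron triflate, CCCCB(CCCC)OS(=O)(=O)C(F)(F)F (boron stays only in 5 and 6)
Why: In this Evans syn-aldol of a crotonate imide, γ-deprotonation gives the Z(O)-dienolate, which should react at Cα through a Zimmerman–Traxler chair on the face opposite the benzyl group, setting C7 (R) and C6 (R) and leaving C8=C9 as a deconjugated vinyl group.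

Step 3
Reactants: 7 aldol imide
Product: 8 (2R,3R)-2-ethenyl-3-hydroxy-N-methoxy-N-methylhex-4-ynamide
Conditions: MeNH(OMe)·HCl, AlMe3, CH2Cl2, −20 → 0 °C
Reagents that add atoms: N,O-dimethylhydroxylamine hydrochloride, CNOC.Cl
Why: Aluminium-amide transamination (Weinreb amide formation) is assisted by the free β-hydroxyl, cleaves only the exocyclic imide bond and should leave C6 and C7 untouched.

Step 4
Reactants: 8 Weinreb amide; 9 5-bromo-2-methylpent-2-ene
Product: 11 (4R,5R)-5-ethenyl-4-hydroxy-10-methylundec-9-en-2-yn-6-one (C11 ketone), via homoprenyl Grignard reagent 10 (not isolated)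
Conditions: 9, Mg, THF, 23 °C; then 8, THF, −20 → 0 °C; aq. NH4Cl
Reagents that add atoms: magnesium, [Mg] (stays only in 10)
Why: The Weinreb ketone synthesis stops at the ketone because collapse to the carbonyl occurs only on work-up, and the low temperature should keep the α-vinyl centre C7 intact.

Step 5
Reactants: 11 β-hydroxy ketone
Product: 12 (4R,5R,6R)-5-ethenyl-6,10-dimethylundec-9-en-2-yne-4,6-diol (6R,7R,11R in dictyol numbering)
Conditions: MeMgBr (4 equiv), CH2Cl2–Et2O, −78 °C
Reagents that add atoms: methylmagnesium bromide, C[Mg]Br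
Why: In this Cram-chelate addition, magnesium bridges O6 and O11 in a six-membered chelate whose far face carries C5 and C8, so methyl should attack from the H6/H7 face and set C11 as (R).

Step 6
Reactants: 12 diol
Product: 14 (4R,5R)-5-[(2R,5R)-5-(2-hydroxypropan-2-yl)-2-methyloxolan-2-yl]hept-6-en-2-yn-4-ol, via 14S epoxide 13 (not isolated)
Conditions: ent-Shi ketone (30 mol %), Oxone, K2CO3, Bu4NHSO4, MeCN–DMM/aq. borate buffer, 0 °C; then CSA (cat.), CH2Cl2, 0 °C
Reagents that add atoms: potassium peroxymonosulfate (Oxone), [K+].[O-]S(=O)(=O)OO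
Why: Shi epoxidation picks the only trisubstituted alkene and sets the (14S)-epoxide by reagent control, and 5-exo-tet opening by the C11 hydroxyl then inverts C14 to (R), giving the 2,5-trans oxolane without touching C11.

Step 7
Reactants: 14 oxolane diol
Product: 15 6-O-TBS ether of 14 (C15–OH free)
Conditions: TBSCl, imidazole, DMAP (cat.), DMF, 23 → 40 °C
Reagents that add atoms: tert-butyldimethylsilyl chloride, CC(C)(C)[Si](C)(C)Cl
Why: Silylation with the chloride and imidazole should take the secondary propargylic alcohol and leave the tertiary carbinol free.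

Step 8
Reactants: 15 silyl ether
Product: 16 2-[(2R,5R)-5-{(3R,4R)-4-(tert-butyldimethylsilyloxy)hept-1-en-5-yn-3-yl}-5-methyloxolan-2-yl]propan-2-yl acetate
Conditions: Ac2O, Et3N, DMAP, CH2Cl2, 23 → 40 °C
Reagents that add atoms: acetic anhydride, CC(=O)OC(C)=O
Why: DMAP-catalysed acylation of the only remaining, tertiary hydroxyl installs the C15 acetate while C6 is masked.

Step 9
Reactants: 17 but-2-yne-1,4-diol
Product: 18 4-(tert-butyldimethylsilyloxy)but-2-yn-1-ol
Conditions: 17 (3 equiv), TBSCl, imidazole, THF, 0 → 23 °C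
Reagents that add atoms: tert-butyldimethylsilyl chloride, CC(C)(C)[Si](C)(C)Cl
Why: Statistical monosilylation with excess symmetrical diol should give mainly the mono-ether.

Step 10
Reactants: 18 monosilyl ether
Product: 19 4-(tert-butyldimethylsilyloxy)but-2-ynyl diethyl phosphate
Conditions: ClP(O)(OEt)2, pyridine, DMAP (cat.), CH2Cl2, 0 °C
Reagents that add atoms: diethyl chlorophosphate, CCOP(=O)(Cl)OCC
Why: O-phosphorylation of the primary propargylic alcohol provides the leaving group for the SN2' coupling.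

Step 11
Reactants: 16 alkene; 19 propargylic phosphate
Product: 21 allene-yne (6R,7R,11R,14R): CH3C≡C–C6H(OTBS)–C7H(oxolanyl)–C8H2–C9H2–C10(CH2OTBS)=C1=C2H2, via B-alkyl-9-BBN 20 (not isolated)
Conditions: (9-BBN)2, THF, 23 → 50 °C; then 19, CuOAc (10 mol %), KOt-Bu, THF, 40 °C
Reagents that add atoms: 9-borabicyclo[3.3.1]nonane, C1CC2CCCC(C1)B2 (stays only in 20)
Why: Anti-Markovnikov hydroboration takes the only terminal alkene in preference to the hindered internal alkyne, and the copper-catalysed γ-selective (SN2') substitution of a propargylic phosphate by an alkylborane should form C9–C10 and the 1,1-disubstituted allene.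

Step 12
Reactants: 21 allene-yne
Product: 22 bicyclic dienone (6R,7R,11R,14R): bicyclo[5.3.0]deca-1(10),4-dien-3-one with 4-Me, 6-OTBS, the 7-oxolanyl side chain and 10-CH2OTBS
Conditions: [Rh(CO)2Cl]2 (10 mol %), CO (1 atm), toluene (0.01 M), 90 °C
Reagents that add atoms: carbon monoxide, [C-]#[O+]
Why: Rh(I) binds the alkyne C4≡C5 and the distal allene π-bond C1=C2, oxidative coupling forms C1–C5, CO inserts, and reductive elimination joins C2–C3–C4. The closest known reaction type is the Rh(I)-catalysed allenic Pauson–Khand reaction of 1,1-disubstituted allene-ynes with four-atom tethers, which is used for guaiane-type bicyclo[5.3.0]decadienones that carry oxygen at C6, a substituent at C7 and a methyl alkyne. Ring B (seven-membered) is closed as the tether ring by the bond from alkyne carbon C5 to the central allene carbon C1, and ring A (five-membered) is closed by the carbonylative [2+2+1] step. No new stereocentre arises: C6, C7, C11 and C14 are spectators under the neutral conditions, and C5 and C1 become sp2 and are set in steps 14 and 16. The step needs distal over proximal allene selectivity, which Rh(I) provides. It also needs suppression of cycloisomerisation, which the substrate secures because the allene terminus C2 is an unsubstituted CH2 with no β-hydrogen path, and dilution should hold back allene oligomerisation.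

Step 13
Reactants: 22 dienone
Product: 23 dienol, (3S)-alcohol of 22 (3β-OH, same face as the 6-OTBS group)
Conditions: (R)-Me-CBS, catecholborane, toluene, −78 °C
Reagents that add atoms: none
Why: In the Corey–Bakshi–Shibata 1,2-reduction the methyl-bearing alkenyl arm C4 acts as the large group and C2H2 as the small one, so the (R)-catalyst should deliver hydride to the α face and set C3 as (S) by reagent control.

Step 14
Reactants: 23 dienol
Product: 26 diene (5S,6S,7R,11R,14R): C3=C4, 5α-H, C1=C10 retained, both TBS ethers intact, via sulfonylhydrazine 24 (not isolated), via allylic diazene 25 (not isolated)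
Conditions: 2-nitrobenzenesulfonohydrazide (NBSH), PPh3, DEAD, N-methylmorpholine, −35 °C; then 23 °C
Reagents that add atoms: 2-nitrobenzenesulfonohydrazide, NNS(=O)(=O)c1ccccc1[N+](=O)[O-] (nitrogen stays only in 24 and 25; the product keeps one H)
Why: In this reductive allylic transposition, Mitsunobu SN2 displacement inverts C3 and places nitrogen on the α face, sulfinate loss gives the diazene, and its suprafacial retro-ene should deliver H to C5 from the α face while the alkene moves to C3=C4.

Step 15
Reactants: 26 bis-silyl ether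
Product: 27 diol (5S,6S,7R,11R,14R): 6-OH and C20H2OH on C10=C1
Conditions: TBAF, AcOH (1:1), THF, 23 → 45 °C
Reagents that add atoms: none
Why: Buffered fluoride cleaves both silyl ethers and should leave the tertiary acetate and the skipped diene untouched.

Step 16
Reactants: 27 diol
Product: 30 target (1R,5R,6S,7R,11R,14R), via sulfonylhydrazine 28 (not isolated), via allylic diazene 29 (not isolated)
Conditions: NBSH, PPh3, DEAD (1.3 equiv each), N-methylmorpholine–THF, −35 °C; then 23 °C
Reagents that add atoms: 2-nitrobenzenesulfonohydrazide, NNS(=O)(=O)c1ccccc1[N+](=O)[O-] (nitrogen stays only in 28 and 29; the product keeps one H)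
Why: The Mitsunobu step should select the primary allylic C20 alcohol over the hindered secondary C6 alcohol, and the retro-ene of the diazene should deliver H to C1 from the open α face, because with 5α-H ring B lies on the β face of C1=C10, which gives the cis fusion and C10=C20H2.

## Compound list

1 | (R)-4-benzyl-1,3-oxazolidin-2-one | O=C1N[C@H](Cc2ccccc2)CO1 | starting material
2 | (E)-but-2-enoyl chloride | C/C=C/C(=O)Cl | starting material
3 | (R)-4-benzyl-3-[(E)-but-2-enoyl]-1,3-oxazolidin-2-one | C/C=C/C(=O)N1[C@H](Cc2ccccc2)COC1=O | intermediate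
4 | but-2-ynal | CC#CC=O | starting material
5 | Z(O)-dibutylboron dienolate of 3 | C=C/C=C(\OB(CCCC)CCCC)N1[C@H](Cc2ccccc2)COC1=O | intermediate
6 | dibutylboron aldolate of 7 | C=C[C@@H](C(=O)N1[C@H](Cc2ccccc2)COC1=O)[C@@H](OB(CCCC)CCCC)C#CC | intermediate
7 | (R)-4-benzyl-3-[(2R,3R)-2-ethenyl-3-hydroxyhex-4-ynoyl]-1,3-oxazolidin-2-one | C=C[C@@H](C(=O)N1[C@H](Cc2ccccc2)COC1=O)[C@@H](O)C#CC | intermediate
8 | (2R,3R)-2-ethenyl-3-hydroxy-N-methoxy-N-methylhex-4-ynamide | C=C[C@@H](C(=O)N(C)OC)[C@@H](O)C#CC | intermediate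
9 | 5-bromo-2-methylpent-2-ene | CC(C)=CCCBr | starting material
10 | 4-methylpent-3-enylmagnesium bromide | CC(C)=CCC[Mg]Br | intermediate
11 | (4R,5R)-5-ethenyl-4-hydroxy-10-methylundec-9-en-2-yn-6-one | C=C[C@@H](C(=O)CCC=C(C)C)[C@@H](O)C#CC | intermediate
12 | (4R,5R,6R)-5-ethenyl-6,10-dimethylundec-9-en-2-yne-4,6-diol | C=C[C@@H]([C@@](O)(C)CCC=C(C)C)[C@@H](O)C#CC | intermediate
13 | (4R,5R,6R)-8-[(2S)-3,3-dimethyloxiran-2-yl]-5-ethenyl-6-methyloct-2-yne-4,6-diol | C=C[C@@H]([C@@](O)(C)CC[C@@H]1OC1(C)C)[C@@H](O)C#CC | intermediate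
14 | (4R,5R)-5-[(2R,5R)-5-(2-hydroxypropan-2-yl)-2-methyloxolan-2-yl]hept-6-en-2-yn-4-ol | C=C[C@@H]([C@@]1(C)CC[C@H](C(C)(C)O)O1)[C@@H](O)C#CC | intermediate
15 | 6-O-TBS ether of 14 | C=C[C@@H]([C@@]1(C)CC[C@H](C(C)(C)O)O1)[C@@H](O[Si](C)(C)C(C)(C)C)C#CC | intermediate
16 | C15 acetate of 15 | C=C[C@@H]([C@@]1(C)CC[C@H](C(C)(C)OC(C)=O)O1)[C@@H](O[Si](C)(C)C(C)(C)C)C#CC | intermediate
17 | but-2-yne-1,4-diol | OCC#CCO | starting material
18 | 4-(tert-butyldimethylsilyloxy)but-2-yn-1-ol | OCC#CCO[Si](C)(C)C(C)(C)C | intermediate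
19 | 4-(tert-butyldimethylsilyloxy)but-2-ynyl diethyl phosphate | CCOP(=O)(OCC)OCC#CCO[Si](C)(C)C(C)(C)C | intermediate
20 | B-alkyl-9-BBN from 16 (boron on C9) | C1CC2CCCC(C1)B2CC[C@@H]([C@@]1(C)CC[C@H](C(C)(C)OC(C)=O)O1)[C@@H](O[Si](C)(C)C(C)(C)C)C#CC | intermediate
21 | allene-yne | C=C=C(CO[Si](C)(C)C(C)(C)C)CC[C@@H]([C@@]1(C)CC[C@H](C(C)(C)OC(C)=O)O1)[C@@H](O[Si](C)(C)C(C)(C)C)C#CC | intermediate
22 | bicyclic dienone | CC(C)(C)[Si](C)(C)OCC=1CC[C@@H]([C@@]3(C)CC[C@H](C(C)(C)OC(C)=O)O3)[C@@H](O[Si](C)(C)C(C)(C)C)C2=C(C)C(=O)CC=12 | intermediate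
23 | (3S)-dienol | CC(C)(C)[Si](C)(C)OCC=1CC[C@@H]([C@@]3(C)CC[C@H](C(C)(C)OC(C)=O)O3)[C@@H](O[Si](C)(C)C(C)(C)C)C2=C(C)[C@@H](O)CC=12 | intermediate
24 | C3 N-(2-nitrobenzenesulfonyl)hydrazine (3α-N) | CC(C)(C)[Si](C)(C)OCC=1CC[C@@H]([C@@]3(C)CC[C@H](C(C)(C)OC(C)=O)O3)[C@@H](O[Si](C)(C)C(C)(C)C)C2=C(C)[C@H](N(N)S(=O)(=O)c4ccccc4[N+](=O)[O-])CC=12 | intermediate
25 | C3 allylic diazene | CC(C)(C)[Si](C)(C)OCC=1CC[C@@H]([C@@]3(C)CC[C@H](C(C)(C)OC(C)=O)O3)[C@@H](O[Si](C)(C)C(C)(C)C)C2=C(C)[C@H](N=N)CC=12 | intermediate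
26 | 5α-H diene, bis-TBS ether | CC(C)(C)[Si](C)(C)OCC=1CC[C@@H]([C@@]3(C)CC[C@H](C(C)(C)OC(C)=O)O3)[C@@H](O[Si](C)(C)C(C)(C)C)[C@H]2C(C)=CCC=12 | intermediate
27 | C6,C20-diol | OCC=1CC[C@@H]([C@@]3(C)CC[C@H](C(C)(C)OC(C)=O)O3)[C@@H](O)[C@H]2C(C)=CCC=12 | intermediate
28 | C20 N-(2-nitrobenzenesulfonyl)hydrazine | NN(CC=1CC[C@@H]([C@@]3(C)CC[C@H](C(C)(C)OC(C)=O)O3)[C@@H](O)[C@H]2C(C)=CCC=12)S(=O)(=O)c1ccccc1[N+](=O)[O-] | intermediate
29 | C20 allylic diazene | N=NCC=1CC[C@@H]([C@@]3(C)CC[C@H](C(C)(C)OC(C)=O)O3)[C@@H](O)[C@H]2C(C)=CCC=12 | intermediate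
30 | target | C=C1CC[C@@H]([C@@]2(C)CC[C@H](C(C)(C)OC(C)=O)O2)[C@@H](O)[C@H]2C(C)=CC[C@@H]12 | target

## Step count and risks

Total step count: 16. Longest linear sequence: 14 (steps 1–8 and 11–16).

**Step 12 (cyclocarbonylation).**
- What may go wrong: the oxidative coupling that closes the seven-membered ring may be slow. The allene may oligomerise, or the allylic silyl ether on the allene may ionise at rhodium.
- Fallback: the C20 oxygen is taken off the allene, and C20/C1 are handled at the very end by positional isomerisation instead of a second transposition. It sets out from 16 (through 20) and comes back at 30.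
- But-2-yn-1-ol is phosphorylated to but-2-ynyl diethyl phosphate F1. Copper-catalysed coupling of F1 with 20 gives the methyl-substituted allene-yne F2, which has the allene substitution pattern with the closest precedent.
- Cyclocarbonylation of F2 gives the 10-methyl dienone F3. CBS reduction gives the (3S)-dienol F4, and the Mitsunobu/diazene transposition gives the 5α-H diene F5. Fluoride then gives the Δ1(10) alcohol F6.
- A photochemical contra-thermodynamic alkene isomerisation closes the sequence. Photoredox oxidation of the tetrasubstituted alkene is followed by deprotonation at the C20 methyl group, capture of the allyl radical by Cr(II), and protodemetalation at C1 from the open α face, which should give 30.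

**Step 14 (first transposition).**
- What may go wrong: the dienylic oxyphosphonium ion may ionise, which would erode the inversion at C3, lead to elimination, or cause attack at a remote position.
- Fallback: hydride is delivered from palladium instead of from a diazene. It sets out from 23 and comes back at 26.
- 23 is formylated (formic acetic anhydride, pyridine) to the 3β-formate F7.
- Pd(0)/PBu3 ionises F7 with inversion, so that palladium sits on the α face. After decarboxylation, the palladium hydride should transfer H to the more substituted terminus C5 on that same face (formate hydrogenolysis of Tsuji type), giving 26.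

**Step 5 (methyl addition).**
- What may go wrong: the Grignard reagent may enolise the α-vinyl ketone, letting C8=C9 drift into conjugation or epimerising C7. Chelate control at C11 may also be incomplete.
- Fallback: Felkin–Anh control replaces chelate control, with the roles of the two carbon groups exchanged. It sets out from 8 and comes back at 15.
- 8 is silylated to the TBS-protected Weinreb amide F8, and MeMgBr gives the methyl ketone F9.
- The organocerium reagent made from 10 and CeCl3 should add anti to the large C6 branch and give the (11R)-tertiary alcohol F10.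
- ent-Shi epoxidation gives the (14S)-epoxide F11, and acid-induced 5-exo closure gives 15.

## Further compounds

F1 | step 12 | but-2-ynyl diethyl phosphate | CC#CCOP(=O)(OCC)OCC
F2 | step 12 | methyl-substituted allene-yne | C=C=C(C)CC[C@@H]([C@@]1(C)CC[C@H](C(C)(C)OC(C)=O)O1)[C@@H](O[Si](C)(C)C(C)(C)C)C#CC
F3 | step 12 | 10-methyl dienone | CC=1CC[C@@H]([C@@]3(C)CC[C@H](C(C)(C)OC(C)=O)O3)[C@@H](O[Si](C)(C)C(C)(C)C)C2=C(C)C(=O)CC=12
F4 | step 12 | (3S)-dienol | CC=1CC[C@@H]([C@@]3(C)CC[C@H](C(C)(C)OC(C)=O)O3)[C@@H](O[Si](C)(C)C(C)(C)C)C2=C(C)[C@@H](O)CC=12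
F5 | step 12 | 5α-H diene | CC=1CC[C@@H]([C@@]3(C)CC[C@H](C(C)(C)OC(C)=O)O3)[C@@H](O[Si](C)(C)C(C)(C)C)[C@H]2C(C)=CCC=12
F6 | step 12 | Δ1(10) alcohol | CC=1CC[C@@H]([C@@]3(C)CC[C@H](C(C)(C)OC(C)=O)O3)[C@@H](O)[C@H]2C(C)=CCC=12
F7 | step 14 | 3β-formate | CC(C)(C)[Si](C)(C)OCC=1CC[C@@H]([C@@]3(C)CC[C@H](C(C)(C)OC(C)=O)O3)[C@@H](O[Si](C)(C)C(C)(C)C)C2=C(C)[C@@H](OC=O)CC=12
F8 | step 5 | TBS-protected Weinreb amide | C=C[C@@H](C(=O)N(C)OC)[C@@H](O[Si](C)(C)C(C)(C)C)C#CC
F9 | step 5 | methyl ketone | C=C[C@@H](C(C)=O)[C@@H](O[Si](C)(C)C(C)(C)C)C#CC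
F10 | step 5 | (11R)-tertiary alcohol | C=C[C@@H]([C@@](O)(C)CCC=C(C)C)[C@@H](O[Si](C)(C)C(C)(C)C)C#CC
F11 | step 5 | (14S)-epoxide | C=C[C@@H]([C@@](O)(C)CC[C@@H]1OC1(C)C)[C@@H](O[Si](C)(C)C(C)(C)C)C#CC
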